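I decide to put the care of this repeat into one number, the rate at which target is lost, and not into the early rates.

in all of them: free catalyst 0.00200 M

| flask | starting material | partner | time |
|---|---|---|---|
| birch | 0.100 M | 0.200 M |  |
| ash | 0.0500 M | 0.150 M |  |
| oak | 0.150 M | 0.200 M |  |
| maple | 0.100 M | 0.200 M | 52 h |

| run | time / h | [target] / M |
|---|---|---|
| birch run | 0.99 | 0.0078 |
| birch run | 3.0 | 0.0232 |
| birch run | 5.7 | 0.0401 |
| birch run | 9.1 | 0.0556 |
| birch run | 13 | 0.0653 |
| ash run | 0.99 | 0.0056 |
| ash run | 3.0 | 0.0155 |
| ash run | 5.7 | 0.0256 |
| ash run | 9.1 | 0.0330 |
| ash run | 13 | 0.0374 |
| oak run | 0.99 | 0.0092 |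
| oak run | 3.0 | 0.0263 |
| oak run | 5.7 | 0.0434 |
| oak run | 9.1 | 0.0609 |
| oak run | 13 | 0.0751 |

(standard deviation of a reading: 5 × 10⁻⁴ M)

- Overall: starting material + partner -> target, with free catalyst as catalyst.
- Constant volume, constant temperature.
- Readings of a species count what is bound in complexes too.
- "The second partner" is partner.
- An order is taken over about fifteen percent of the charge, up and down.

1. the exponent of [partner] in the starting rate at the charge of the birch run (at the point where two percent of the starting material have become target)
2. the exponent of [starting material] in the starting rate at the charge of the birch run (at the point where two percent of the starting material have become target) (one fixed amount of target, the same in the runs compared)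
3. target in the maple run at 52 h, as a share of the starting material charged

Starting material is the limiting reagent in the maple run, with less of it charged than of partner, and maple repeats the birch charge. So I solve it at both ends and join them. Early, target builds. Birch climbs at 0.00456 M h⁻¹ between 5.7 h and 9.1 h, and I take the join time tj as the moment it crosses half of its charge, which I put at 7.87 h. Late, I let a full charge of target fall as exp(−k(t−tj)), where k is the share of target lost per hour.

Which number matters? The early rates and both orders act through tj. If tj were off by half, the exponent would move by 8.92% of itself, whereas the same error in k moves it by half. So k must be known well, and tj need not.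

Now k itself. Birch and ash share an excess of partner of 0.100 M, so birch near 0.0500 M of target stands at the fresh ash charge. Ash opens at 0.00566 M h⁻¹, and birch, around 0.0478 M of target, runs slower. I read that shortfall as target lost, which gives the loss constant k, the shortfall in rate per unit of target 0.0229 h⁻¹. Its scatter is 0.0114 h⁻¹.

A weakening catalyst would give a like shortfall, and the readings stop at 13 h. I commit to lost target, so the reading to watch is maple at 52 h. I reckon 36.3%, with a span from 22.0% to 60.2%.

The forecast gives 0.7, 0.3 and 87%, on another reading of the shortfall: “This points to catalyst death”.

The flask gives 0.77, 0.25 and 29.5%.

    free catalyst + starting material → catalyst-substrate complex (308.9 M⁻¹ h⁻¹)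
    catalyst-substrate complex + partner → target + free catalyst (49.32 M⁻¹ h⁻¹)
    free catalyst + impurity → spent catalyst
    target → decomposed product (0.02808 h⁻¹)

Maple stands 6.8 percentage points below my share. In these steps target goes to decomposed product with 0.0281 h⁻¹. Put to use on the oak run, my k times its 13 h reading gives an estimated drain of 0.00172 M h⁻¹, which is 18.1% of the early oak rate of 0.0095 M h⁻¹. With k3 in place of my k, the same reading gives 0.00211 M h⁻¹, which is 22.2% of that rate.

Readings and results stem from a simulated flask on assumed constants; scatter was added.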